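Product in this flask is paid for in partner, which reaches the solution as the solid reagent dissolves and then turns either substrate into its product. Taking one partner per product, call 125 % of the substrate charge, the solid reagent charged as a fraction of both substrates charged together, the allowance: it is the ceiling that the solid reagent puts on the product's fraction. The substrates themselves cap that fraction at 100 %, and in this flask the allowance stands above that cap, so substrate is the limiting reagent.

| flask | left-handed substrate | right-handed substrate | solid reagent | remark | time |
|---|---|---|---|---|---|
| summer | 11 mM | 11 mM | 55 mM | run made earlier |  |
| flask | 22 mM | 22 mM | 55.0 mM |  | 2.0 min |

summer run (percent of the left-handed substrate and right-handed substrate together charged)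

| time / s | left-handed product / % | right-handed product / % |
|---|---|---|
| 10.0 | 5.9 | 3.8 |
| 12.0 | 6.5 | 3.0 |
| 15.0 | 10.3 | 4.4 |
| 25.0 | 16.4 | 8.7 |

(each reading ± 0.5 percentage points)

- partner is single-handed; left-handed substrate and right-handed substrate are mirror images of each other, charged as a racemate, each of them at the stated concentration
- solid, in amounts per volume of the solution: solid reagent
- at the start none of the solid reagent is in solution
- an excess is the difference of the two amounts in percent of their sum
- an excess is below zero if the other one leads
- the handed part of partner does not stay in what it makes, so the products of the two hands are mirror images too

* left-handed product and right-handed product together, in percent of the left-handed substrate and right-handed substrate charged together, at 2.0 min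
* excess of left-handed product over right-handed product in the product at 2.0 min
* whether the exchange between left-handed substrate and right-handed substrate keeps pace with the reaction: how far the product's excess at 2.0 min gets from its value without exchange to its value with instant exchange (above 80 % keeps pace, below 20 % hardly takes part, else lags behind)

My own reckoning starts from the last summer reading, 25.1 % of product at 25.0 s. Read as first order in substrate, it gives a constant of 0.0116 s⁻¹ and so 75.0 % at 2.0 min. Put that answer back in: it stands below the allowance, so the solid reagent charged covers that much product, and the second round keeps the figure.

The forecast says 68 %, less than my figure, with an excess of 22 % and an exchange that lags behind, weighing first order against the case that “dissolution of the solid limits the rate”.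

The flask gives 79.3 %, more than both figures, an excess of 19.5 %, and an exchange that lags behind, 35 % of the way.

    partner + left-handed substrate → left-handed product (k = 3.09 M⁻¹ s⁻¹)
    partner + right-handed substrate → right-handed product (k = 1.62 M⁻¹ s⁻¹)
    left-handed substrate ⇌ right-handed substrate (k = 0.00710 s⁻¹)
    solid reagent ⇌ partner, rate k4*(cs4 - [partner]) while solid is left; crystals form when [partner] > cs4 (solubility = 7.00 mM, k = 0.347 s⁻¹)
    partner ⇌ dormant form (K = 0.949, k = 0.151 s⁻¹)

Each step taken net, partner in the flask is made 1.05 times as fast as it is used up at 0.523 min and 1.04 times at 2.00 min, while the product stands below the allowance of 125 % and 13.3 % of the solid's own charge is still undissolved. The neighbouring flask with 33 mM of solid reagent has an allowance of 75.0 % and its solid is gone, 0 % of its own charge; it gives 67.2 % of product, and partner with dormant form holds 7.79 % of the substrate charge.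

The numbers in the tables stem from a simulated flask on assumed constants; scatter was added.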